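A direct plan would make the chain by an aldol reaction and close the ring at the benzylic carbon: the α-benzyloxy aldehyde A1 would add the silyloxydiene A2 under MgBr2 chelation to give the β-hydroxy enone A3, acid would close A3 by 6-endo oxa-Michael addition to the tetrahydropyranone A4, and hydride reduction to A5 followed by hydrogenolysis of three benzyl ethers would finish.
Weak step, the chelation-controlled aldol: ring carbon C6, from which every other centre is relayed, would depend on Mg chelation of a configurationally labile α-alkoxy aldehyde whose own preparation (three functional-group steps) builds no skeleton.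
Weak step, the acid-mediated oxa-Michael closure: a β-hydroxy ketone next to an enone would be prone to dehydration or retro-aldol cleavage, and C2 would be set only by equilibration.
Weak step, the final hydrogenolysis: three benzyl ethers would have to be cleaved while the ring C2–O1 bond, itself a p-oxygenated benzylic ether, must survive.

**Retrosynthetic overview of the new route**
1. Feature used: the tetrahydropyran ring (O1, C2–C6) has its oxygen function at C4 between a cis-2,6 pair and an aryl group on C2. This is the retron of a hetero-Diels–Alder reaction in which C2=O1 is an aromatic aldehyde.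
2. Key disconnection: C2–C3 and O1–C6 are formed together from vanillin acetate 11 (C2 and the guaiacyl ring) and the 2-silyloxydiene 10 (C3–C6 and the complete C1′ side chain). The only ring closes in this step, and C2/C6 are set as a pair by a chiral Cr(III) catalyst and the endo rule.
3. Diene 10 ⇐ γ-hydroxy enone 8 (one-pot O-silylation/enolisation) ⇐ cross-metathesis of allylic alcohol 6 with methyl vinyl ketone ⇐ (S)-epichlorohydrin, an aryl Grignard reagent and a C1 ylide.
4. End game: L-Selectride on ketone 13 (axial C4–OH; the aryl acetate is cleaved in the same flask), then fluoride.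
5. Weak steps avoided by design: C1′ comes from epichlorohydrin and C6 from catalyst control, so there is no α-alkoxy aldehyde and no chelate aldol. The ring oxygen is the aldehyde oxygen, so no acyclic β-hydroxy ketone and no reversible oxa-Michael step exist. There are no benzyl ethers: the phenol acetate activates the aldehyde and the silyl ethers leave with fluoride.

Key step: step 5

Assumption: compounds 1, 2, 7 and 11 are taken as commercial. The sense of induction of the chromium catalyst is assigned by analogy with simple aldehydes and would be confirmed on the first run; if it were opposite, the antipodal catalyst would be used.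

Step 1
Reactants: 1 (4-bromophenoxy)triisopropylsilane; 2 (S)-epichlorohydrin [(S)-2-(chloromethyl)oxirane]
Product: 4 (2S)-1-chloro-3-[4-(triisopropylsilyloxy)phenyl]propan-2-ol, via [4-(triisopropylsilyloxy)phenyl]magnesium bromide 3 (not isolated)
Conditions: Mg, THF, 40 °C; then CuI (10 mol %), 2, THF, −40 → 0 °C; aq work-up
Reagents that add atoms: none
Why: Copper-catalysed Grignard opening of the epoxide at its CH2 group (the C–Cl bond and the stereocentre of 2 are not touched), so the future C1′ carbinol is taken intact from (S)-epichlorohydrin.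

Step 2
Reactants: 4 (2S)-1-chloro-3-[4-(triisopropylsilyloxy)phenyl]propan-2-ol
Product: 6 (2S)-1-[4-(triisopropylsilyloxy)phenyl]but-3-en-2-ol, via (2S)-2-[4-(triisopropylsilyloxy)benzyl]oxirane 5 (not isolated)
Conditions: Me3S+ I− (4 equiv), n-BuLi (3.8 equiv), THF, −10 °C → rt
Reagents that add atoms: trimethylsulfonium iodide, C[S+](C)C.[I-]
Why: One-carbon homologation of an epoxide to an allylic alcohol with excess dimethylsulfonium methylide (Corey–Chaykovsky-type ylide): base closes 4 to epoxide 5, the ylide opens it at CH2 and elimination of dimethyl sulfide from the betaine should give the vinyl carbinol, the stereocentre never being a reaction site.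

Step 3
Reactants: 6 (2S)-1-[4-(triisopropylsilyloxy)phenyl]but-3-en-2-ol; 7 methyl vinyl ketone (but-3-en-2-one)
Product: 8 (3E,5S)-5-hydroxy-6-[4-(triisopropylsilyloxy)phenyl]hex-3-en-2-one
Conditions: Hoveyda–Grubbs II catalyst (5 mol %), 7 (4 equiv), CH2Cl2, 40 °C
Reagents that add atoms: none
Why: Olefin cross-metathesis of a secondary allylic alcohol with an enone, which should give the E-enone with ethylene as the only co-product; the free hydroxyl is tolerated, so no protecting step is spent.

Step 4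
Reactants: 8 (3E,5S)-5-hydroxy-6-[4-(triisopropylsilyloxy)phenyl]hex-3-en-2-one
Product: 10 (3E,5S)-2,5-bis(tert-butyldimethylsilyloxy)-6-[4-(triisopropylsilyloxy)phenyl]hexa-1,3-diene, via (3E,5S)-5-(tert-butyldimethylsilyloxy)-6-[4-(triisopropylsilyloxy)phenyl]hex-3-en-2-one 9 (not isolated)
Conditions: TBSOTf (2.4 equiv), Et3N (4 equiv), CH2Cl2, −78 → 0 °C; cold NaHCO3 work-up, Et3N-deactivated silica
Reagents that add atoms: tert-butyldimethylsilyl trifluoromethanesulfonate, CC(C)(C)[Si](C)(C)OS(=O)(=O)C(F)(F)F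
Why: One silyl triflate does two jobs, O-silylation of the carbinol and then soft enolisation of the methyl ketone at its only kinetically accessible α-position, to give the cross-conjugated 2-silyloxydiene.

Step 5
Reactants: 10 (3E,5S)-2,5-bis(tert-butyldimethylsilyloxy)-6-[4-(triisopropylsilyloxy)phenyl]hexa-1,3-diene; 11 vanillin acetate (4-formyl-2-methoxyphenyl acetate)
Product: 13 4-{(2R,6S)-6-[(1S)-1-(tert-butyldimethylsilyloxy)-2-[4-(triisopropylsilyloxy)phenyl]ethyl]-4-oxotetrahydro-2H-pyran-2-yl}-2-methoxyphenyl acetate, via 4-{(2R,6S)-4-(tert-butyldimethylsilyloxy)-6-[(1S)-1-(tert-butyldimethylsilyloxy)-2-[4-(triisopropylsilyloxy)phenyl]ethyl]-3,6-dihydro-2H-pyran-2-yl}-2-methoxyphenyl acetate 12 (not isolated)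
Conditions: tridentate Schiff-base Cr(III)Cl catalyst from 3-(1-adamantyl)-2-hydroxy-5-methylbenzaldehyde and (1R,2S)-1-amino-2-indanol (10 mol %), 4 Å MS, 10 (1.3 equiv), minimal EtOAc, rt, 48 h; then TFA (cat.), wet CH2Cl2, 0 °C
Reagents that add atoms: none
Why: The Lewis-acidic Cr(III) centre binds the aldehyde and the 2-silyloxydiene adds in a concerted, asynchronous [4+2] cycloaddition (C2–C3 leading, O1–C6 following); the closest known reaction type is the Cr(III)–Schiff-base-catalysed hetero-Diels–Alder reaction of 4-substituted 2-silyloxybutadienes with aldehydes, which joins complex fragments as cis-2,6-tetrahydropyran-4-ones. The tetrahydropyran, the only ring of the target, closes in this [4+2] mode, so no acyclic hydroxy ketone is ever present to dehydrate or cleave. C2 is set by the catalyst, which should expose the Re face of the bound aldehyde, and C6 follows from the endo transition state with the E-diene, which places the aryl group and the side chain cis. The further selectivity needed is the pairing of this catalyst-fixed sense with the resident C1′ centre (6S with 1′S); the E-disubstituted diene terminus has only hydrogen cis to C1′, so allylic strain and the intrinsic facial bias of the diene are small and the catalyst should dominate. The acetate keeps the phenol from binding chromium and makes the otherwise electron-rich aldehyde a competent heterodienophile. Mild acid then hydrolyses the silyl enol ether 12 to ketone 13 without touching C2, C6, the alkyl TBS ether or the aryl TIPS ether.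

Step 6
Reactants: 13 4-{(2R,6S)-6-[(1S)-1-(tert-butyldimethylsilyloxy)-2-[4-(triisopropylsilyloxy)phenyl]ethyl]-4-oxotetrahydro-2H-pyran-2-yl}-2-methoxyphenyl acetate
Product: 15 (2R,4S,6S)-6-[(1S)-1-(tert-butyldimethylsilyloxy)-2-[4-(triisopropylsilyloxy)phenyl]ethyl]-2-(4-hydroxy-3-methoxyphenyl)tetrahydro-2H-pyran-4-ol, via 4-{(2R,4S,6S)-6-[(1S)-1-(tert-butyldimethylsilyloxy)-2-[4-(triisopropylsilyloxy)phenyl]ethyl]-4-hydroxytetrahydro-2H-pyran-2-yl}-2-methoxyphenyl acetate 14 (not isolated)
Conditions: L-Selectride (3.5 equiv), THF, −78 °C, then 0 °C; aq work-up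
Reagents that add atoms: none
Why: Diastereoselective ketone reduction in which the bulky trialkylborohydride attacks the chair of the 2,6-diequatorial tetrahydropyranone along the equatorial trajectory and should give the axial (4S) alcohol trans to both substituents; the excess hydride then cleaves the aryl acetate reductively, so the guaiacyl phenol is freed without a step of its own.

Step 7
Reactants: 15 (2R,4S,6S)-6-[(1S)-1-(tert-butyldimethylsilyloxy)-2-[4-(triisopropylsilyloxy)phenyl]ethyl]-2-(4-hydroxy-3-methoxyphenyl)tetrahydro-2H-pyran-4-ol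
Product: 16 rhoiptelol B, (2R,4S,6S)-2-(4-hydroxy-3-methoxyphenyl)-6-[(1S)-1-hydroxy-2-(4-hydroxyphenyl)ethyl]tetrahydro-2H-pyran-4-ol
Conditions: TBAF (4 equiv), AcOH (4 equiv), THF, 0 °C → rt
Reagents that add atoms: none
Why: Fluoride-mediated desilylation of the alkyl TBS and aryl TIPS ethers, buffered with acetic acid so that the p-hydroxybenzylic C2–O1 bond sees neither strong base nor acid and no stereocentre is touched.

**Compound list**
1 | (4-bromophenoxy)triisopropylsilane | Brc1ccc(O[Si](C(C)C)(C(C)C)C(C)C)cc1 | starting material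
2 | (S)-epichlorohydrin | ClC[C@@H]1CO1 | starting material
3 | [4-(triisopropylsilyloxy)phenyl]magnesium bromide | Br[Mg]c1ccc(O[Si](C(C)C)(C(C)C)C(C)C)cc1 | intermediate
4 | (2S)-1-chloro-3-[4-(triisopropylsilyloxy)phenyl]propan-2-ol | ClC[C@@H](O)Cc1ccc(O[Si](C(C)C)(C(C)C)C(C)C)cc1 | intermediate
5 | (2S)-2-[4-(triisopropylsilyloxy)benzyl]oxirane | C1[C@@H](O1)Cc2ccc(O[Si](C(C)C)(C(C)C)C(C)C)cc2 | intermediate
6 | (2S)-1-[4-(triisopropylsilyloxy)phenyl]but-3-en-2-ol | C=C[C@@H](O)Cc1ccc(O[Si](C(C)C)(C(C)C)C(C)C)cc1 | intermediate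
7 | methyl vinyl ketone | C=CC(C)=O | starting material
8 | (3E,5S)-5-hydroxy-6-[4-(triisopropylsilyloxy)phenyl]hex-3-en-2-one | CC(=O)/C=C/[C@@H](O)Cc1ccc(O[Si](C(C)C)(C(C)C)C(C)C)cc1 | intermediate
9 | (3E,5S)-5-(tert-butyldimethylsilyloxy)-6-[4-(triisopropylsilyloxy)phenyl]hex-3-en-2-one | CC(=O)/C=C/[C@@H](O[Si](C)(C)C(C)(C)C)Cc1ccc(O[Si](C(C)C)(C(C)C)C(C)C)cc1 | intermediate
10 | (3E,5S)-2,5-bis(tert-butyldimethylsilyloxy)-6-[4-(triisopropylsilyloxy)phenyl]hexa-1,3-diene | C=C(O[Si](C)(C)C(C)(C)C)/C=C/[C@@H](O[Si](C)(C)C(C)(C)C)Cc1ccc(O[Si](C(C)C)(C(C)C)C(C)C)cc1 | intermediate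
11 | vanillin acetate (4-formyl-2-methoxyphenyl acetate) | COc1cc(C=O)ccc1OC(C)=O | starting material
12 | 4-{(2R,6S)-4-(tert-butyldimethylsilyloxy)-6-[(1S)-1-(tert-butyldimethylsilyloxy)-2-[4-(triisopropylsilyloxy)phenyl]ethyl]-3,6-dihydro-2H-pyran-2-yl}-2-methoxyphenyl acetate | COc1cc([C@H]2CC(O[Si](C)(C)C(C)(C)C)=C[C@@H]([C@@H](O[Si](C)(C)C(C)(C)C)Cc3ccc(O[Si](C(C)C)(C(C)C)C(C)C)cc3)O2)ccc1OC(C)=O | intermediate
13 | 4-{(2R,6S)-6-[(1S)-1-(tert-butyldimethylsilyloxy)-2-[4-(triisopropylsilyloxy)phenyl]ethyl]-4-oxotetrahydro-2H-pyran-2-yl}-2-methoxyphenyl acetate | COc1cc([C@H]2CC(=O)C[C@@H]([C@@H](O[Si](C)(C)C(C)(C)C)Cc3ccc(O[Si](C(C)C)(C(C)C)C(C)C)cc3)O2)ccc1OC(C)=O | intermediate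
14 | 4-{(2R,4S,6S)-6-[(1S)-1-(tert-butyldimethylsilyloxy)-2-[4-(triisopropylsilyloxy)phenyl]ethyl]-4-hydroxytetrahydro-2H-pyran-2-yl}-2-methoxyphenyl acetate | COc1cc([C@H]2C[C@H](O)C[C@@H]([C@@H](O[Si](C)(C)C(C)(C)C)Cc3ccc(O[Si](C(C)C)(C(C)C)C(C)C)cc3)O2)ccc1OC(C)=O | intermediate
15 | (2R,4S,6S)-6-[(1S)-1-(tert-butyldimethylsilyloxy)-2-[4-(triisopropylsilyloxy)phenyl]ethyl]-2-(4-hydroxy-3-methoxyphenyl)tetrahydro-2H-pyran-4-ol | COc1cc([C@H]2C[C@H](O)C[C@@H]([C@@H](O[Si](C)(C)C(C)(C)C)Cc3ccc(O[Si](C(C)C)(C(C)C)C(C)C)cc3)O2)ccc1O | intermediate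
16 | rhoiptelol B, (2R,4S,6S)-2-(4-hydroxy-3-methoxyphenyl)-6-[(1S)-1-hydroxy-2-(4-hydroxyphenyl)ethyl]tetrahydro-2H-pyran-4-ol | COc1cc([C@H]2C[C@H](O)C[C@@H]([C@@H](O)Cc3ccc(O)cc3)O2)ccc1O | target

**Total step count:** 7. **Longest linear sequence:** 7 steps (1 and 2 → 16).

**Steps most likely to fail, with fallbacks**

Step 5 (hetero-Diels–Alder). What may go wrong: slow turnover with the aromatic aldehyde, or erosion of facial selectivity if the catalyst and the C1′ centre are mismatched. Fallback: the ring would be closed from the other end in two stages. Alcohol 8 would be silylated on oxygen only (TBSCl, imidazole) to give isolated 9. Its diisopinocampheylboron enolate (Ipc2BCl enantiomer chosen for Re-face attack, Et3N, Et2O, −78 °C) would be added to aldehyde 11 to give the β-hydroxy enone 4-[(1R,4E,6S)-6-(tert-butyldimethylsilyloxy)-1-hydroxy-3-oxo-7-[4-(triisopropylsilyloxy)phenyl]hept-4-en-1-yl]-2-methoxyphenyl acetate F1. A 6-endo oxa-Michael addition of the benzylic hydroxyl to the enone (cat. Pd(MeCN)4(BF4)2 or Amberlyst-15, CH2Cl2) would then return to ketone 13 as the thermodynamic 2,6-cis isomer.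

Step 3 (cross-metathesis). What may go wrong: stalled conversion, dimerisation of methyl vinyl ketone, or Ru-hydride isomerisation of the allylic alcohol to a ketone. Fallback: olefination in place of metathesis. Alcohol 6 would be silylated (TBSCl, imidazole) to (2S)-2-(tert-butyldimethylsilyloxy)-1-[4-(triisopropylsilyloxy)phenyl]but-3-ene F2. Ozonolysis (O3, CH2Cl2, −78 °C; PPh3) would give (2S)-2-(tert-butyldimethylsilyloxy)-3-[4-(triisopropylsilyloxy)phenyl]propanal F3, used at once in a Horner–Wadsworth–Emmons reaction with dimethyl (2-oxopropyl)phosphonate (LiCl, iPr2NEt, MeCN). This would give enone 9, which re-enters step 4 at the enolisation stage.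

Step 2 (one-pot chlorohydrin to allylic alcohol). What may go wrong: incomplete elimination of the betaine, or attack of the excess ylide and base on the aryl silyl ether. Fallback: a stepwise carbanion route. Chlorohydrin 4 would be closed with NaOH to the isolated epoxide 5. Opening with lithiated methyl phenyl sulfoxide (LDA, THF, −78 → 0 °C) would give the γ-hydroxy sulfoxide (2S)-4-(phenylsulfinyl)-1-[4-(triisopropylsilyloxy)phenyl]butan-2-ol F4. Thermal syn-elimination of the sulfoxide (toluene, CaCO3, 110 °C) would return to allylic alcohol 6.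

**Further compounds**
F1 | step 5 | 4-[(1R,4E,6S)-6-(tert-butyldimethylsilyloxy)-1-hydroxy-3-oxo-7-[4-(triisopropylsilyloxy)phenyl]hept-4-en-1-yl]-2-methoxyphenyl acetate | COc1cc([C@H](O)CC(=O)/C=C/[C@@H](O[Si](C)(C)C(C)(C)C)Cc2ccc(O[Si](C(C)C)(C(C)C)C(C)C)cc2)ccc1OC(C)=O
F2 | step 3 | (2S)-2-(tert-butyldimethylsilyloxy)-1-[4-(triisopropylsilyloxy)phenyl]but-3-ene | C=C[C@@H](O[Si](C)(C)C(C)(C)C)Cc1ccc(O[Si](C(C)C)(C(C)C)C(C)C)cc1
F3 | step 3 | (2S)-2-(tert-butyldimethylsilyloxy)-3-[4-(triisopropylsilyloxy)phenyl]propanal | O=C[C@@H](O[Si](C)(C)C(C)(C)C)Cc1ccc(O[Si](C(C)C)(C(C)C)C(C)C)cc1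
F4 | step 2 | (2S)-4-(phenylsulfinyl)-1-[4-(triisopropylsilyloxy)phenyl]butan-2-ol | O=S(CC[C@@H](O)Cc1ccc(O[Si](C(C)C)(C(C)C)C(C)C)cc1)c1ccccc1
A1 | direct plan | (S)-2-(benzyloxy)-3-[4-(benzyloxy)phenyl]propanal | O=C[C@H](Cc1ccc(OCc2ccccc2)cc1)OCc1ccccc1
A2 | direct plan | (E)-{[4-(4-(benzyloxy)-3-methoxyphenyl)buta-1,3-dien-2-yl]oxy}trimethylsilane | COc1cc(/C=C/C(=C)O[Si](C)(C)C)ccc1OCc1ccccc1
A3 | direct plan | (1E,5S,6S)-6-(benzyloxy)-1-[4-(benzyloxy)-3-methoxyphenyl]-7-[4-(benzyloxy)phenyl]-5-hydroxyhept-1-en-3-one | COc1cc(/C=C/C(=O)C[C@H](O)[C@@H](OCc2ccccc2)Cc2ccc(OCc3ccccc3)cc2)ccc1OCc1ccccc1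
A4 | direct plan | (2R,6S)-2-[4-(benzyloxy)-3-methoxyphenyl]-6-{(1S)-1-(benzyloxy)-2-[4-(benzyloxy)phenyl]ethyl}tetrahydro-4H-pyran-4-one | COc1cc([C@H]2CC(=O)C[C@@H]([C@@H](OCc3ccccc3)Cc3ccc(OCc4ccccc4)cc3)O2)ccc1OCc1ccccc1
A5 | direct plan | (2R,4S,6S)-2-[4-(benzyloxy)-3-methoxyphenyl]-6-{(1S)-1-(benzyloxy)-2-[4-(benzyloxy)phenyl]ethyl}tetrahydro-2H-pyran-4-ol | COc1cc([C@H]2C[C@H](O)C[C@@H]([C@@H](OCc3ccccc3)Cc3ccc(OCc4ccccc4)cc3)O2)ccc1OCc1ccccc1
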